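**Retrosynthetic overview**
- Last operations: hydrogenolysis of eight benzyl ethers and one blocking bromine; before that, the bond between the diarylmethine carbon on C4 and C6 of ring A of ent-afzelechin is made by Friedel–Crafts addition to a p-quinone methide (C8 blocked by Br).
- Key disconnection O1–C2 of the tetrahydrofuran (ring O1–C2–C3–C4–C5). C2 is both benzylic to the 4-oxygenated aryl ring and β to the C3 aroyl ketone, and O1 sits on C5, 1,4 to C2. The ring is therefore the oxa-Michael isomer of a C5 alkoxide plus a C2=C3 enone, and both are unmasked together when an aryllithium opens an α-arylidene γ-butyrolactone (ring O1–C5–C4–C3–C(=O)).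
- Lactone: C2=C3 by aldol condensation, C5 by Felkin–Anh reduction/lactonisation, C4 by Evans syn-aldol reaction of a succinate imide with 4-silyloxybenzaldehyde.
- Ring order: γ-lactone (step 6), then tetrahydrofuran by ring transposition (step 8); the chroman ring comes with the flavan, made from (−)-epiafzelechin by C2 epimerisation, benzylation and C8 bromination.

Key step: step 8

Remark on the chemistry: the flavan unit of the target is (2S,3R), i.e. ent-afzelechin, so purchasable (−)-epiafzelechin (2R,3R) is inverted at C2; 1-bromo-2,4-bis(benzyloxy)benzene (9) is taken as purchasable. TBS = tert-butyldimethylsilyl, Bn = benzyl.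

**Step 1**
Reactants: 1 4-(tert-butoxy)-4-oxobutanoic acid; 2 (S)-4-benzyloxazolidin-2-one
Product: 4 tert-butyl 4-[(S)-4-benzyl-2-oxooxazolidin-3-yl]-4-oxobutanoate, via mixed pivalic anhydride 3 (not isolated)
Conditions: PivCl, Et3N, THF, −20 °C; then LiCl, 2, rt
Reagents that add atoms: none
Why: N-acylation of the oxazolidinone through the mixed pivalic anhydride (LiCl/Et3N protocol) is a standard way to N-acyl oxazolidinones and forms no stereocentre.

**Step 2**
Reactants: 4 the succinate imide; 5 4-(TBS-oxy)benzaldehyde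
Product: 6 tert-butyl (3S,4S)-3-[(S)-4-benzyl-2-oxooxazolidine-3-carbonyl]-4-hydroxy-4-[4-(TBS-oxy)phenyl]butanoate
Conditions: Bu2BOTf, i-Pr2NEt, CH2Cl2, 0 °C; 5, −78 → 0 °C; then H2O2, MeOH, pH 7 buffer
Reagents that add atoms: none
Why: Evans syn-aldol reaction: the Z boron enolate (enolisation only at the imide α-CH2) adds through a chair Zimmerman–Traxler transition state on the face away from the auxiliary benzyl group, which should set the later ring carbon C4 and the carbinol carbon as the (3S,4S) syn pair.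

**Step 3**
Reactants: 6 the aldol adduct
Product: 7 tert-butyl (3S,4S)-4-hydroxy-3-[methoxy(methyl)carbamoyl]-4-[4-(TBS-oxy)phenyl]butanoate
Conditions: MeNHOMe·HCl, AlMe3, CH2Cl2, −10 °C → rt
Reagents that add atoms: N,O-dimethylhydroxylamine hydrochloride, CNOC.Cl
Why: aluminium amide transamination of a β-hydroxy N-acyloxazolidinone to the Weinreb amide is assisted by the free β-hydroxyl, leaves the tert-butyl ester alone and touches no stereocentre.

**Step 4**
Reactants: 7 the hydroxy Weinreb amide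
Product: 8 tert-butyl (3S,4S)-3-[methoxy(methyl)carbamoyl]-4-(TBS-oxy)-4-[4-(TBS-oxy)phenyl]butanoate
Conditions: TBSOTf, 2,6-lutidine, CH2Cl2, 0 °C
Reagents that add atoms: tert-butyldimethylsilyl triflate, CC(C)(C)[Si](C)(C)OS(=O)(=O)C(F)(F)F
Why: standard silylation of a secondary alcohol, which removes this oxygen as a competing nucleophile in steps 6 and 8 and makes the carbinol arm the large substituent for step 6.

**Step 5**
Reactants: 8 the silylated Weinreb amide; 9 1-bromo-2,4-bis(benzyloxy)benzene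
Product: 11 tert-butyl (3S,4S)-3-[2,4-bis(benzyloxy)benzoyl]-4-(TBS-oxy)-4-[4-(TBS-oxy)phenyl]butanoate, via 2,4-bis(benzyloxy)phenylmagnesium bromide 10 (not isolated)
Conditions: 9, Mg turnings, I2 (cat.), THF, 45 °C; then 8, THF, −20 → 0 °C; aq. NH4Cl
Reagents that add atoms: none
Why: Weinreb ketone synthesis with an aryl Grignard reagent: the magnesium chelate of the tetrahedral intermediate stops over-addition and keeps the α-stereocentre from enolising until the quench, and the weakly basic Grignard reagent should neither attack the tert-butyl ester nor trigger β-elimination of the silyloxy group at 0 °C.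

**Step 6**
Reactants: 11 the keto ester
Product: 13 (4R,5S)-5-[2,4-bis(benzyloxy)phenyl]-4-{(S)-(TBS-oxy)[4-(TBS-oxy)phenyl]methyl}dihydrofuran-2(3H)-one (4,5-cis), via lithium alkoxide of the reduced keto ester 12 (not isolated)
Conditions: LiBH(s-Bu)3, THF, −78 °C; then warm to rt; H2O
Reagents that add atoms: none
Why: Felkin–Anh reduction: the bulky hydride should attack anti to the large α-substituent (the silyloxy(aryl)methyl arm) past the α-hydrogen, which gives the alkoxide that lactonises onto the tert-butyl ester (5-exo-trig) to the lactone with the C4 arm and the C5 aryl group cis.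

**Step 7**
Reactants: 13 the cis lactone; 14 4-(benzyloxy)benzaldehyde
Product: 17 (3E,4R,5S)-3-[4-(benzyloxy)benzylidene]-5-[2,4-bis(benzyloxy)phenyl]-4-{(S)-(TBS-oxy)[4-(TBS-oxy)phenyl]methyl}dihydrofuran-2(3H)-one, via lithium aldolate 15 (not isolated), via aldol mesylate 16 (not isolated)
Conditions: LiN(SiMe3)2, THF, −78 °C; 14; then MsCl, −78 → 0 °C; DBU, rt
Reagents that add atoms: none
Why: aldol addition of the lactone lithium enolate followed by mesylation and E1cB elimination is the usual aldol condensation route to α-arylidene lactones; C4 and C5 are not acidic under these conditions and either alkene isomer serves in step 8.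

**Step 8**
Reactants: 17 the α-arylidene lactone; 9 1-bromo-2,4-bis(benzyloxy)benzene
Product: 22 [(2R,3R,4R,5S)-2-[4-(benzyloxy)phenyl]-5-[2,4-bis(benzyloxy)phenyl]-4-{(S)-(TBS-oxy)[4-(TBS-oxy)phenyl]methyl}tetrahydrofuran-3-yl][2,4-bis(benzyloxy)phenyl]methanone, via 2,4-bis(benzyloxy)phenyllithium 18 (not isolated), via lithium lactolate 19 (not isolated), via ring-opened lithium alkoxide enone 20 (not isolated), via lithium enolate of the tetrahydrofuran 21 (not isolated)
Conditions: 9 (1.05 equiv), n-BuLi (1.0 equiv), THF, −78 °C; 17, −78 → 0 °C; AcOH; then DBU (cat.), rt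
Reagents that add atoms: none
Why: Proposed new method: the aryllithium 18 attacks the conjugated lactone carbonyl of 17 (1,2-addition) to give lactolate 19, whose collapse on warming unmasks in one event the C5 lithium alkoxide (O1) and the aryl enone C2=C3–C(=O)Ar of 20; O1 then adds to C2 and the ketone enolate 21 results, so that the tetrahydrofuran closes through the new O1–C2 bond in a formally 5-endo-trig oxa-Michael mode that is reversible and is pulled forward by the stabilised enolate. The closest known reaction types are the mono-addition of aryllithiums to γ-lactones, which gives γ-hydroxy ketones, and the base-mediated 5-endo-trig oxa-Michael closure of γ-hydroxy vinyl sulfones and α-(2-hydroxyalkyl) enones to 3-substituted tetrahydrofurans. In net terms the lactone ring O1–C5–C4–C3–C(=O) is transposed into the ring O1–C5–C4–C3–C2 and the former lactone carbon ends as the exocyclic aroyl carbon. The new stereocentres C2 and C3 are set under thermodynamic control (retro-oxa-Michael/re-addition and enolisation with DBU) by the fixed cis pair C4/C5: the aroyl group at C3 goes trans to the bulky C4 arm and the aryl group at C2 trans to the aroyl group, hence cis to the C5 aryl group. The step needs carbonyl attack instead of conjugate attack or deprotonation at C4, which the hard aryllithium at −78 °C and the β-aryl substituent of the enoate should secure, and it needs O1 to be the only oxygen nucleophile, which the silyl ether on the side-chain carbinol secures.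

**Step 9**
Reactants: 22 the bis-silyl tetrahydrofuran
Product: 23 [(2R,3R,4S,5S)-2-[4-(benzyloxy)phenyl]-5-[2,4-bis(benzyloxy)phenyl]-4-[(S)-hydroxy(4-hydroxyphenyl)methyl]tetrahydrofuran-3-yl][2,4-bis(benzyloxy)phenyl]methanone
Conditions: Bu4NF, AcOH, THF, 0 °C → rt
Reagents that add atoms: none
Why: fluoride cleaves the aryl and the alkyl silyl ether, and the acetic acid buffer keeps the medium non-basic so that no retro-oxa-Michael opening lets the freed carbinol oxygen exchange with O1.

**Step 10**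
Reactants: 24 (−)-epiafzelechin, (2R,3R)-2-(4-hydroxyphenyl)chromane-3,5,7-triol
Product: 25 ent-afzelechin, (2S,3R)-2-(4-hydroxyphenyl)chromane-3,5,7-triol
Conditions: aq. phosphate buffer (pH 7), N2, 100 °C; reversed-phase chromatography
Reagents that add atoms: none
Why: thermal C2 epimerisation of 2,3-cis flavan-3-ols runs through reversible opening of the pyran ring to the ring B p-quinone methide and should give an equilibrium mixture from which the 2,3-trans (2S,3R) epimer is separated, C3 being untouched.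

**Step 11**
Reactants: 25 ent-afzelechin
Product: 26 (2S,3R)-5,7-bis(benzyloxy)-2-[4-(benzyloxy)phenyl]chroman-3-ol
Conditions: BnBr, K2CO3, DMF, rt
Reagents that add atoms: benzyl bromide, BrCc1ccccc1
Why: Williamson etherification with carbonate alkylates only the three phenols and leaves the secondary 3-hydroxyl free.

**Step 12**
Reactants: 26 the tribenzyl ether
Product: 27 (2S,3R)-5,7-bis(benzyloxy)-2-[4-(benzyloxy)phenyl]-8-bromochroman-3-ol
Conditions: NBS, CH2Cl2, −78 °C → rt
Reagents that add atoms: N-bromosuccinimide, O=C1CCC(=O)N1Br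
Why: electrophilic bromination of 5,7-di-O-benzyl flavan-3-ols goes to C8 of the phloroglucinol-type ring A, which leaves C6 as the only nucleophilic position of that ring.

**Step 13**
Reactants: 23 the p-hydroxybenzylic alcohol; 27 the 8-bromo flavan (3 equiv)
Product: 29 [(2R,3R,4R,5S)-2-[4-(benzyloxy)phenyl]-5-[2,4-bis(benzyloxy)phenyl]-4-{(S)-[(2S,3R)-5,7-bis(benzyloxy)-2-[4-(benzyloxy)phenyl]-8-bromo-3-hydroxychroman-6-yl](4-hydroxyphenyl)methyl}tetrahydrofuran-3-yl][2,4-bis(benzyloxy)phenyl]methanone, via p-quinone methide 28 (not isolated)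
Conditions: (PhO)2P(O)OH (10 mol%), 4 Å MS, CH2Cl2, −20 °C → rt
Reagents that add atoms: none
Why: Friedel–Crafts alkylation by 1,6-addition of C6 of the flavan to the p-quinone methide, which a weak acid forms from the p-hydroxybenzylic alcohol without ionising the ring C–O bonds; 1,3-allylic strain should hold C4–H in the quinone methide plane, the C5 arm with its cis aryl group shields one face, and attack from the C3 side gives the (S) diarylmethine.

**Step 14**
Reactants: 29 the protected bromo precursor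
Product: 30 [(2R,3R,4R,5S)-5-(2,4-dihydroxyphenyl)-2-(4-hydroxyphenyl)-4-{(S)-(4-hydroxyphenyl)[(2S,3R)-3,5,7-trihydroxy-2-(4-hydroxyphenyl)chroman-6-yl]methyl}tetrahydrofuran-3-yl](2,4-dihydroxyphenyl)methanone (target)
Conditions: H2 (1 atm), Pd(OH)2/C, Et3N, THF/MeOH, rt
Reagents that add atoms: none
Why: catalytic hydrogenolysis should remove the eight benzyl ethers and the C8 bromine (Et3N takes up HBr) under mild conditions that normally leave o-hydroxyaryl ketones and the cyclic benzylic ethers intact.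

**Compound list**
1 | 4-(tert-butoxy)-4-oxobutanoic acid | CC(C)(C)OC(=O)CCC(=O)O | starting material
2 | (S)-4-benzyloxazolidin-2-one | O=C1OC[C@H](Cc2ccccc2)N1 | starting material
3 | mixed pivalic anhydride of 1 | CC(C)(C)OC(=O)CCC(=O)OC(=O)C(C)(C)C | intermediate (not isolated)
4 | tert-butyl 4-[(S)-4-benzyl-2-oxooxazolidin-3-yl]-4-oxobutanoate | CC(C)(C)OC(=O)CCC(=O)N1[C@@H](Cc2ccccc2)COC1=O | intermediate
5 | 4-(TBS-oxy)benzaldehyde | O=Cc1ccc(O[Si](C)(C)C(C)(C)C)cc1 | starting material
6 | Evans syn-aldol adduct (3S,4S) | CC(C)(C)OC(=O)C[C@H](C(=O)N1[C@@H](Cc2ccccc2)COC1=O)[C@H](O)c1ccc(O[Si](C)(C)C(C)(C)C)cc1 | intermediate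
7 | hydroxy Weinreb amide (3S,4S) | CC(C)(C)OC(=O)C[C@H](C(=O)N(C)OC)[C@H](O)c1ccc(O[Si](C)(C)C(C)(C)C)cc1 | intermediate
8 | bis-silyl Weinreb amide (3S,4S) | CC(C)(C)OC(=O)C[C@H](C(=O)N(C)OC)[C@H](O[Si](C)(C)C(C)(C)C)c1ccc(O[Si](C)(C)C(C)(C)C)cc1 | intermediate
9 | 1-bromo-2,4-bis(benzyloxy)benzene | Brc1ccc(OCc2ccccc2)cc1OCc1ccccc1 | starting material
10 | 2,4-bis(benzyloxy)phenylmagnesium bromide | Br[Mg]c1ccc(OCc2ccccc2)cc1OCc1ccccc1 | intermediate (not isolated)
11 | aryl ketone tert-butyl ester (3S,4S) | CC(C)(C)OC(=O)C[C@H](C(=O)c1ccc(OCc2ccccc2)cc1OCc1ccccc1)[C@H](O[Si](C)(C)C(C)(C)C)c1ccc(O[Si](C)(C)C(C)(C)C)cc1 | intermediate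
12 | lithium alkoxide of the reduced keto ester | CC(C)(C)OC(=O)C[C@@H]([C@H](O[Si](C)(C)C(C)(C)C)c1ccc(O[Si](C)(C)C(C)(C)C)cc1)[C@H]([O-])c1ccc(OCc2ccccc2)cc1OCc1ccccc1.[Li+] | intermediate (not isolated)
13 | cis lactone (4R,5S) | O=C1C[C@@H]([C@H](O[Si](C)(C)C(C)(C)C)c2ccc(O[Si](C)(C)C(C)(C)C)cc2)[C@@H](c2ccc(OCc3ccccc3)cc2OCc2ccccc2)O1 | intermediate
14 | 4-(benzyloxy)benzaldehyde | O=Cc1ccc(OCc2ccccc2)cc1 | starting material
15 | lithium aldolate of 13 (mixture at the two new centres) | O=C1C(C([O-])c2ccc(OCc3ccccc3)cc2)[C@@H]([C@H](O[Si](C)(C)C(C)(C)C)c2ccc(O[Si](C)(C)C(C)(C)C)cc2)[C@@H](c2ccc(OCc3ccccc3)cc2OCc2ccccc2)O1.[Li+] | intermediate (not isolated)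
16 | aldol mesylate | O=C1C(C(OS(C)(=O)=O)c2ccc(OCc3ccccc3)cc2)[C@@H]([C@H](O[Si](C)(C)C(C)(C)C)c2ccc(O[Si](C)(C)C(C)(C)C)cc2)[C@@H](c2ccc(OCc3ccccc3)cc2OCc2ccccc2)O1 | intermediate (not isolated)
17 | α-arylidene lactone (3E,4R,5S) | O=C1/C(=C/c2ccc(OCc3ccccc3)cc2)[C@@H]([C@H](O[Si](C)(C)C(C)(C)C)c2ccc(O[Si](C)(C)C(C)(C)C)cc2)[C@@H](c2ccc(OCc3ccccc3)cc2OCc2ccccc2)O1 | intermediate
18 | 2,4-bis(benzyloxy)phenyllithium | [Li]c1ccc(OCc2ccccc2)cc1OCc1ccccc1 | intermediate (not isolated)
19 | lithium lactolate (aryllithium adduct of 17) | [Li+].[O-]C1(c2ccc(OCc3ccccc3)cc2OCc2ccccc2)/C(=C/c2ccc(OCc3ccccc3)cc2)[C@@H]([C@H](O[Si](C)(C)C(C)(C)C)c2ccc(O[Si](C)(C)C(C)(C)C)cc2)[C@@H](c2ccc(OCc3ccccc3)cc2OCc2ccccc2)O1 | intermediate (not isolated)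
20 | ring-opened lithium alkoxide enone | O=C(c1ccc(OCc2ccccc2)cc1OCc1ccccc1)/C(=C/c1ccc(OCc2ccccc2)cc1)[C@@H]([C@H](O[Si](C)(C)C(C)(C)C)c1ccc(O[Si](C)(C)C(C)(C)C)cc1)[C@H]([O-])c1ccc(OCc2ccccc2)cc1OCc1ccccc1.[Li+] | intermediate (not isolated)
21 | lithium enolate of the tetrahydrofuran | [Li+].[O-]C(c1ccc(OCc2ccccc2)cc1OCc1ccccc1)=C1[C@@H]([C@H](O[Si](C)(C)C(C)(C)C)c2ccc(O[Si](C)(C)C(C)(C)C)cc2)[C@@H](c2ccc(OCc3ccccc3)cc2OCc2ccccc2)OC1c1ccc(OCc2ccccc2)cc1 | intermediate (not isolated)
22 | bis-silyl 3-aroyl tetrahydrofuran (2R,3R,4R,5S) | O=C(c1ccc(OCc2ccccc2)cc1OCc1ccccc1)[C@@H]1[C@@H]([C@H](O[Si](C)(C)C(C)(C)C)c2ccc(O[Si](C)(C)C(C)(C)C)cc2)[C@@H](c2ccc(OCc3ccccc3)cc2OCc2ccccc2)O[C@H]1c1ccc(OCc2ccccc2)cc1 | intermediate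
23 | p-hydroxybenzylic alcohol of the tetrahydrofuran (2R,3R,4S,5S) | O=C(c1ccc(OCc2ccccc2)cc1OCc1ccccc1)[C@@H]1[C@@H]([C@H](O)c2ccc(O)cc2)[C@@H](c2ccc(OCc3ccccc3)cc2OCc2ccccc2)O[C@H]1c1ccc(OCc2ccccc2)cc1 | intermediate
24 | (−)-epiafzelechin (2R,3R) | c1c(O)cc2c(c1O)C[C@@H](O)[C@@H](c1ccc(O)cc1)O2 | starting material
25 | ent-afzelechin (2S,3R) | c1c(O)cc2c(c1O)C[C@@H](O)[C@H](c1ccc(O)cc1)O2 | intermediate
26 | 5,7,4'-tri-O-benzyl ent-afzelechin | c1c(OCc3ccccc3)cc2c(c1OCc1ccccc1)C[C@@H](O)[C@H](c1ccc(OCc3ccccc3)cc1)O2 | intermediate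
27 | 8-bromo-5,7,4'-tri-O-benzyl ent-afzelechin | c1c(OCc3ccccc3)c(Br)c2c(c1OCc1ccccc1)C[C@@H](O)[C@H](c1ccc(OCc3ccccc3)cc1)O2 | intermediate
28 | p-quinone methide from 23 | O=C(c1ccc(OCc2ccccc2)cc1OCc1ccccc1)[C@@H]1[C@@H](C=C2C=CC(=O)C=C2)[C@@H](c2ccc(OCc3ccccc3)cc2OCc2ccccc2)O[C@H]1c1ccc(OCc2ccccc2)cc1 | intermediate (not isolated)
29 | protected bromo precursor of the target | O=C(c1ccc(OCc2ccccc2)cc1OCc1ccccc1)[C@@H]1[C@@H]([C@@H](c2ccc(O)cc2)c2c(OCc3ccccc3)c(Br)c3c(c2OCc2ccccc2)C[C@@H](O)[C@H](c2ccc(OCc4ccccc4)cc2)O3)[C@@H](c2ccc(OCc3ccccc3)cc2OCc2ccccc2)O[C@H]1c1ccc(OCc2ccccc2)cc1 | intermediate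
30 | CNP0251055.1 | O=C(c1ccc(O)cc1O)[C@@H]1[C@@H]([C@@H](c2ccc(O)cc2)c2c(O)cc3c(c2O)C[C@@H](O)[C@H](c2ccc(O)cc2)O3)[C@@H](c2ccc(O)cc2O)O[C@H]1c1ccc(O)cc1 | target

**Step count and risks**
Total step count: 14. Longest linear sequence: 11 steps (steps 1–9, 13, 14).

Steps most likely to fail:

Step 8 (Proposed new method). The aryllithium may add in conjugate fashion or deprotonate C4–H instead of attacking the lactone carbonyl, and the lithium alkoxide may rest as the cyclic hemiketal instead of closing onto C2. The fallback is stepwise, uses known reactions and needs no arylidene lactone. It sets out from lactone 13: one equivalent of aryllithium 18 at −78 °C should give, by the usual mono-addition to a γ-lactone, the γ-hydroxy ketone F1 (in equilibrium with its lactol). Claisen–Schmidt condensation of F1 with aldehyde 14 (KOH, EtOH/THF, 40 °C) gives the hydroxy enone, which under the same protic, reversible conditions should close by intramolecular oxa-Michael addition to the thermodynamic tetrahydrofuran. The hydroxide also cleaves the aryl silyl ether, so the product is the mono-silyl phenol F2; the conditions of step 9 then give 23, where the fallback rejoins the route.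

Step 13. Three processes may interfere: poor facial selectivity at the diarylmethine carbon (or self-alkylation on the dialkoxyphenyl ring of a second molecule), tautomerisation of the quinone methide to the vinylphenol with loss of the C4 configuration, and acid ionisation of the O1–C5 bond with epimerisation at C5. The fallback reverses the order of arylation and ring transposition, so that the Friedel–Crafts reaction runs on the lactone, where O1 is acylated and C3 is sp2. It sets out from 17: Bu4NF/AcOH gives the desilylated arylidene lactone F3, and arylation with 27 under the conditions of step 13 gives the flavan-bearing arylidene lactone F4. The conditions of step 8 with 3.05 equivalents of 18 (two are used up by the phenol and the flavan 3-hydroxyl) then give 29 directly, where the fallback rejoins the route.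

Step 14. Over-reduction may occur (hydrogenolysis of the benzylic O1–C2 and O1–C5 bonds once the phenols are free, or reduction of the aryl ketone), or the bromine may be lost incompletely. The fallback debenzylates without hydrogen: from 29, BCl3 with pentamethylbenzene (CH2Cl2, −78 °C) should give the 8-bromo derivative of the target F5. A brief transfer hydrogenolysis of the C–Br bond (Pd/C, HCO2NH4, MeOH, rt), which is much faster than benzylic C–O cleavage, then gives 30.

**Further compounds**
F1 | step 8 | γ-hydroxy ketone from 13 and aryllithium 18 (open form of the lactol) | O=C(c1ccc(OCc2ccccc2)cc1OCc1ccccc1)C[C@@H]([C@H](O[Si](C)(C)C(C)(C)C)c1ccc(O[Si](C)(C)C(C)(C)C)cc1)[C@H](O)c1ccc(OCc2ccccc2)cc1OCc1ccccc1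
F2 | step 8 | tetrahydrofuran 22 with the aryl silyl ether cleaved (free phenol, carbinol still silylated) | O=C(c1ccc(OCc2ccccc2)cc1OCc1ccccc1)[C@@H]1[C@@H]([C@H](O[Si](C)(C)C(C)(C)C)c2ccc(O)cc2)[C@@H](c2ccc(OCc3ccccc3)cc2OCc2ccccc2)O[C@H]1c1ccc(OCc2ccccc2)cc1
F3 | step 13 | arylidene lactone 17 with both silyl groups removed | O=C1/C(=C/c2ccc(OCc3ccccc3)cc2)[C@@H]([C@H](O)c2ccc(O)cc2)[C@@H](c2ccc(OCc3ccccc3)cc2OCc2ccccc2)O1
F4 | step 13 | arylidene lactone carrying the 8-bromo flavan at the diarylmethine carbon | O=C1/C(=C/c2ccc(OCc3ccccc3)cc2)[C@@H]([C@@H](c2ccc(O)cc2)c2c(OCc3ccccc3)c(Br)c3c(c2OCc2ccccc2)C[C@@H](O)[C@H](c2ccc(OCc4ccccc4)cc2)O3)[C@@H](c2ccc(OCc3ccccc3)cc2OCc2ccccc2)O1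
F5 | step 14 | 8-bromo derivative of the target | O=C(c1ccc(O)cc1O)[C@@H]1[C@@H]([C@@H](c2ccc(O)cc2)c2c(O)c(Br)c3c(c2O)C[C@@H](O)[C@H](c2ccc(O)cc2)O3)[C@@H](c2ccc(O)cc2O)O[C@H]1c1ccc(O)cc1
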